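Remark: positions are numbered as in azulene (C1, C2, C3, C3a, C4 to C8, C8a; epoxide on C1/C2, isopropyl on C4, ester on C5, carbinol at C7); α means the face of H‑3a; compounds 1, 4, 12 and 20 are taken to be catalogue compounds.

## Analysis of the target

The target is a trans‑fused hydroazulene. Its five‑membered ring (C1, C2, C3, C3a, C8a) carries a trisubstituted 1,2‑epoxide with a methyl group on C2. Its seven‑membered ring (C3a, C4, C5, C6, C7, C8, C8a) carries an isopropyl group on C4, the 3‑hydroxy‑4‑methoxybenzoate on C5 and a tertiary methyl carbinol at C7.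

There are seven stereocentres (C1, C2, C3a, C4, C5, C7, C8a). H‑8a is β and H‑3a is α; the isopropyl group, the C5 ester oxygen, the C7 hydroxyl and the epoxide oxygen all lie on the α‑face, while H‑4, H‑5 and both methyl groups are β.

The epoxide is acid‑labile, the tertiary alcohol can eliminate, the aryl ester is base‑labile and the free phenol is easily oxidised, so epoxide and phenol should appear last.

The synthesis is hard for four reasons: the seven‑membered ring; the contiguous C8a–C3a–C4–C5 array, in which C4 bears only an isopropyl group and has no neighbouring function once the ring exists; the cis‑1,3‑dioxygenation at C5/C7 with one tertiary centre; and an epoxide on the α‑face of C1=C2, the face next to the C8a–C8 bond.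

The feature that is exploited is the segment C5(O)–C6H2–C7(CH3)(OH)–C8H2 of the seven‑membered ring. It is an isobutene unit (C6, C7, C8 and the C7 methyl) oxidised at its central carbon and bonded through its two CH2 termini to C5 and to C8a. This is the imprint of a 2‑(silylmethyl)allyl reagent that acts twice as a nucleophile.

A second feature is that C5, at the carboxyl level, can be tied through oxygen to C2 across the five‑membered ring (C5–O–C2). This lactone bridge is not in the target, but it makes C4 part of a rigid bicycle and makes C8a the γ‑carbon of an allylic ester.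

## Retrosynthetic reasoning

**Phenol and epoxide (26 ⇒ 25 ⇒ 24).** The phenol is unmasked last, and the epoxide is introduced just before, because both are the most fragile groups. The C1–O and C2–O bonds are cut back to the C1=C2 olefin of 24. The forward epoxidation must reach the α‑face, which is the face flanked by C8; the α‑oriented C7 hydroxyl, two carbons away through C8, is used as the directing group.

**Ester C5–O (24 ⇒ 19 + 22).** The acyl–oxygen bond is cut to diol 19 and the silyl‑protected acid 22 (from 20). The forward acylation has only to distinguish a secondary from a tertiary hydroxyl and does not touch a stereocentre.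

**C7 carbinol (19 ⇒ 18 ⇒ 17).** The C7–OH and the C7 methyl are traced to the exocyclic methylene of 17 through spiro‑epoxide 18. Cutting here lets the C5 hydroxyl set C7: directed epoxidation puts oxygen on C7 cis to C5–OH, and hydride turns the epoxide CH2 into the methyl group.

**Key disconnection C5–C6 (17 ⇒ 16).** The seven‑membered ring is cut between the carbinol carbon C5 and the CH2 terminus C6 of the isobutene unit. This gives the monocyclic aldehyde 16, which carries the allylsilane on C8a and the α‑isopropyl aldehyde on C3a. This cut is chosen because the forward Hosomi–Sakurai closure forms the ring, sets C5 under control of C4 and leaves exactly the methylene needed for C7. An allylsilane, not a plain 2‑methylallyl group, is required so that the nucleophile outruns the C1=C2 olefin.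

**C8–C8a bond and trans ring fusion (16 ⇒ 15 ⇒ 14 ⇒ 11 + 12).** After redox adjustment to acid 14, the C8a–C8 bond is cut. In the forward sense the Grignard reagent 13 (from 12) opens the bridged allylic lactone 11 in an anti‑SN2' reaction. One step gives the trans relationship of the two arms, the C1=C2 olefin with its methyl group, and the free C5 carboxyl.

**Temporary lactone and C4 (11 ⇒ 9 ⇒ 7).** The C5–O–C2 bridge is cut to enone ester 7 and a methyl nucleophile. In the bicycle, C4 is an enolisable lactone α‑carbon whose preferred (equatorial isopropyl) configuration is that of the target, so the epimer mixture 9 converges to 11.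

**Side chain on the ring (7 ⇒ 6 ⇒ 3 + 4).** The C3a–C4 bond is cut to the purchased enone 4 and ketene silyl acetal 3 (from 1). The single bought stereocentre of 4 directs the addition and is then removed by elimination; every other stereocentre is relayed from C3a.

## Alternatives that were turned down

**Alternative 1: ring‑closing metathesis at C6=C7 (the textbook route).**
- Disconnection: the seven‑membered ring is cut at a C6=C7 olefin; C5–C6 comes from a vinyl addition.
- Forward: aldehyde A1 (the 2‑methylallyl counterpart of 16) adds vinylmagnesium bromide to give diene carbinol A2; the second‑generation Grubbs catalyst closes cycloheptenol A3; directed epoxidation and hydride opening at C6 then lead to 19.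
- Turned down because:
  - C5 is set in an intermolecular addition to an α‑branched aldehyde, with open‑chain Felkin control only.
  - The metathesis must make a trisubstituted olefin in a seven‑membered ring from a 1,1‑disubstituted partner, next to a free allylic alcohol (prone to ruthenium hydride isomerisation) and a second trisubstituted olefin.
  - C7 then depends on a regioselective opening of a 2,3‑epoxy alcohol.
  - It needs one step more than the chosen closure and gives weaker control of C5.

**Alternative 2: dirhodium‑catalysed cyclopropanation/Cope rearrangement ([4+3]).**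
- Disconnection: C4–C5 and C8–C8a are formed together from two acyclic pieces.
- Forward: vinyldiazoacetate A4 and silyloxydiene A5 react with Rh2(R‑DOSP)4 to give cycloheptadiene A6, with C4 and C5 cis and absolute control from the catalyst.
- Turned down because:
  - The five‑membered ring and both ring‑fusion centres are still missing; C8a emerges sp2 and carries an ester carbon that must be cut down to the C1 methine.
  - Conjugate addition at C3a, protonation at C8a and four to five further steps are needed for the cyclopentene.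
  - The cyclopropanation occurs at a 1,1‑disubstituted terminus, where methyl and alkenyl compete for the position cis to the vinyl group, so part of the material is a trans‑divinylcyclopropane that rearranges only under forcing conditions.
  - The count rises to about seventeen steps.

**Alternative 3: rhodium‑catalysed [5+2] cycloaddition of a tethered alkyne and vinylcyclopropane.**
- Disconnection: C3a–C8a and C4–C5 are formed at once; the tether becomes the five‑membered ring.
- Forward: enyne A7 with [Rh(CO)2Cl]2, then hydrolysis of the enol ether, gives bicyclic ketone A8.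
- Turned down because:
  - Both rings form in one step, but C3a=C4 comes out as a tetrasubstituted olefin, and H‑3a and H‑4 must end up trans, which a syn hydrogenation cannot deliver.
  - C5 arrives as a plain CH2 whose oxygenation would rely on an unselective allylic oxidation.
  - The C2 methylidene must be isomerised regioselectively to C1=C2.
  - Only C8a is created, under no control; the step builds the skeleton but none of the seven stereocentres.

Key step: step 9

## Route

Step 1
Reactants: 1 methyl 3-methylbutanoate
Product: 3 [(1-methoxy-3-methylbut-1-en-1-yl)oxy]trimethylsilane (E/Z mixture), via lithium enolate 2 (not isolated)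
Conditions: LiN(i-Pr)2 (LDA), THF, −78 °C; then Me3SiCl, −78 → 23 °C; distillation
Reagents that add atoms: chlorotrimethylsilane, C[Si](C)(C)Cl
Why: O‑silylation of the ester enolate gives the ketene silyl acetal for a Mukaiyama–Michael addition; its geometry does not matter because the carbon it creates (later C4) is corrected in step 5.

Step 2
Reactants: 3 [(1-methoxy-3-methylbut-1-en-1-yl)oxy]trimethylsilane; 4 (4R)-4-[(tert-butyldimethylsilyl)oxy]cyclopent-2-en-1-one
Product: 6 methyl 2-[(1S,2R)-2-[(tert-butyldimethylsilyl)oxy]-4-oxocyclopentyl]-3-methylbutanoate (both epimers at C2 of the butanoate), via silyl enol ether 5 (not isolated)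
Conditions: Me3SiOTf (5 mol %), CH2Cl2, −78 °C; then 10 % aq. citric acid, THF, 0 °C
Reagents that add atoms: none
Why: Mukaiyama–Michael addition; the donor adds to the β‑carbon anti to the neighbouring silyloxy group, which fixes the ring carbon that becomes C3a, and mild acid hydrolyses only the trimethylsilyl enol ether.

Step 3
Reactants: 6 methyl 2-[(1S,2R)-2-[(tert-butyldimethylsilyl)oxy]-4-oxocyclopentyl]-3-methylbutanoate
Product: 7 methyl 3-methyl-2-[(1R)-4-oxocyclopent-2-en-1-yl]butanoate (both epimers at C2 of the butanoate)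
Conditions: DBU, CH2Cl2, 0 °C
Reagents that add atoms: none
Why: E1cB elimination of the β‑silyloxy group transposes the enone, so the centre set in step 2 becomes the γ‑carbon (C3a) and the former silyloxy carbon becomes the olefinic C8a.

Step 4
Reactants: 7 methyl 3-methyl-2-[(1R)-4-oxocyclopent-2-en-1-yl]butanoate
Product: 9 (1S,5R)-1-methyl-4-(propan-2-yl)-2-oxabicyclo[3.2.1]oct-6-en-3-one (both C4 epimers), via cerium alkoxide 8 (not isolated)
Conditions: MeLi, CeCl3, THF, −78 °C; then 23 °C
Reagents that add atoms: methylcerium dichloride, C[Ce](Cl)Cl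
Why: The non‑basic organocerium reagent adds 1,2 to the enone anti to the C3a side chain, so the tertiary alkoxide at C2 is cis to the ester arm and closes the bridged δ‑lactone by intramolecular acyl substitution (methoxide is the weaker base); an alkoxide on the other face cannot lactonise and is separated.

Step 5
Reactants: 9 (1S,5R)-1-methyl-4-(propan-2-yl)-2-oxabicyclo[3.2.1]oct-6-en-3-one (both C4 epimers)
Product: 11 (1S,4S,5R)-1-methyl-4-(propan-2-yl)-2-oxabicyclo[3.2.1]oct-6-en-3-one, via lithium enolate 10 (not isolated)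
Conditions: LiN(i-Pr)2 (LDA), THF, −78 °C; then AcOH, −78 °C
Reagents that add atoms: none
Why: Enolisation erases C4, and kinetic protonation of the bicyclic lactone enolate from the face of the one‑carbon bridge (C3H2), away from the two‑carbon olefin bridge, leaves the isopropyl group equatorial; this is also the more stable epimer and is the C4 configuration of the target.

Step 6
Reactants: 11 (1S,4S,5R)-1-methyl-4-(propan-2-yl)-2-oxabicyclo[3.2.1]oct-6-en-3-one; 12 [2-(chloromethyl)prop-2-en-1-yl]trimethylsilane
Product: 14 (2S)-3-methyl-2-[(1R,2S)-4-methyl-2-{2-[(trimethylsilyl)methyl]prop-2-en-1-yl}cyclopent-3-en-1-yl]butanoic acid, via Grignard reagent 13 (not isolated)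
Conditions: 12, Mg, THF, 0 °C; then slow addition to 11, CuBr·SMe2 (20 mol %), THF–Me2S, −78 → −40 °C; aq. NH4Cl, then citric acid
Reagents that add atoms: none
Why: Copper‑catalysed anti‑SN2' opening of an allylic lactone by a Grignard reagent; the C8–C8a bond forms on the face opposite the departing carboxylate bridge, hence trans to the C3a arm, the bridgehead α‑carbon C2 cannot be attacked, and the double bond moves to C1=C2 with its methyl group.

Step 7
Reactants: 14 (2S)-3-methyl-2-[(1R,2S)-4-methyl-2-{2-[(trimethylsilyl)methyl]prop-2-en-1-yl}cyclopent-3-en-1-yl]butanoic acid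
Product: 15 (2S)-3-methyl-2-[(1R,2S)-4-methyl-2-{2-[(trimethylsilyl)methyl]prop-2-en-1-yl}cyclopent-3-en-1-yl]butan-1-ol
Conditions: LiAlH4, THF, 0 → 23 °C
Reagents that add atoms: none
Why: Hydride reduction of the carboxylic acid to the primary alcohol; the allylsilane and both olefins are inert and the carboxylate does not enolise, so C4 is safe.

Step 8
Reactants: 15 (2S)-3-methyl-2-[(1R,2S)-4-methyl-2-{2-[(trimethylsilyl)methyl]prop-2-en-1-yl}cyclopent-3-en-1-yl]butan-1-ol
Product: 16 (2S)-3-methyl-2-[(1R,2S)-4-methyl-2-{2-[(trimethylsilyl)methyl]prop-2-en-1-yl}cyclopent-3-en-1-yl]butanal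
Conditions: Dess–Martin periodinane, NaHCO3, CH2Cl2, 0 °C
Reagents that add atoms: none
Why: Dess–Martin oxidation under bicarbonate buffer gives the α‑branched aldehyde without epimerising C4 and without the acid that would protodesilylate the allylsilane.

Step 9
Reactants: 16 (2S)-3-methyl-2-[(1R,2S)-4-methyl-2-{2-[(trimethylsilyl)methyl]prop-2-en-1-yl}cyclopent-3-en-1-yl]butanal
Product: 17 (3aR,4S,5R,8aS)-2-methyl-7-methylidene-4-(propan-2-yl)-3,3a,4,5,6,7,8,8a-octahydroazulen-5-ol
Conditions: BF3·OEt2, CH2Cl2, −78 °C; aq. NaHCO3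
Reagents that add atoms: none
Why: BF3 binds the aldehyde oxygen and the terminal CH2 of the 2‑substituted allylsilane (C6) adds to C5; the β‑silyl cation then loses Me3SiF to leave the exocyclic C7=CH2. This is an intramolecular Hosomi–Sakurai reaction, and the closest known type is the Lewis‑acid cyclisation of ω‑formyl 2‑(silylmethyl)allyl chains to 3‑methylenecycloalkanols, seven‑membered cases included. One ring is closed, the seven‑membered carbocycle, by forming C5–C6: the carbonyl is attacked in the exo mode (7‑exo‑trig, oxygen left outside the ring), while both carbons of the reacting C6=C7 π bond end up inside the ring. The trans ring fusion (C3a, C8a) and C4 are already fixed in 16, so C5 is the only new stereocentre. In the chair‑like transition state the C4 isopropyl group is pseudo‑equatorial and anti to the incoming C6 (Felkin–Anh), and the complexed C=O is synclinal to the C6=C7 bond; this should place the C5 oxygen cis to the isopropyl group, i.e. (5R). The step needs chemoselectivity for the allylsilane over the trisubstituted C1=C2 olefin, which could attack the activated aldehyde in a Prins manner; this is secured by the much higher nucleophilicity of the allylsilane at −78 °C. It also needs the C4 centre α to the aldehyde to survive, which a non‑basic Lewis acid at low temperature allows.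

Step 10
Reactants: 17 (3aR,4S,5R,8aS)-2-methyl-7-methylidene-4-(propan-2-yl)-3,3a,4,5,6,7,8,8a-octahydroazulen-5-ol
Product: 18 (2R,3a'R,4'S,5'R,8a'S)-2'-methyl-4'-(propan-2-yl)-3',3a',4',5',8',8a'-hexahydro-6'H-spiro[oxirane-2,7'-azulen]-5'-ol
Conditions: VO(acac)2 (5 mol %), t-BuOOH, CH2Cl2, 0 → 23 °C
Reagents that add atoms: tert-butyl hydroperoxide, CC(C)(C)OO
Why: Hydroxyl‑directed epoxidation: the vanadium alkoxide of the homoallylic C5–OH delivers oxygen to the same face of the exocyclic C7=CH2 bond, so C7–O is cis to C5–O; the remote C1=C2 olefin is not activated.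

Step 11
Reactants: 18 (2R,3a'R,4'S,5'R,8a'S)-2'-methyl-4'-(propan-2-yl)-3',3a',4',5',8',8a'-hexahydro-6'H-spiro[oxirane-2,7'-azulen]-5'-ol
Product: 19 (3aR,4S,5R,7R,8aS)-2,7-dimethyl-4-(propan-2-yl)-3,3a,4,5,6,7,8,8a-octahydroazulene-5,7-diol
Conditions: LiAlH4, THF, 0 → 23 °C
Reagents that add atoms: none
Why: Hydride opens the 1,1‑disubstituted epoxide at its unhindered CH2 terminus (SN2), which turns that carbon into the C7 methyl group and leaves the tertiary hydroxyl on C7 cis to C5–OH.

Step 12
Reactants: 20 3-hydroxy-4-methoxybenzoic acid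
Product: 22 3-[(tert-butyldimethylsilyl)oxy]-4-methoxybenzoic acid, via silyl ester 21 (not isolated)
Conditions: t-BuMe2SiCl (2.4 equiv), imidazole, DMF, 23 °C; then AcOH–H2O–THF, 23 °C
Reagents that add atoms: tert-butyldimethylsilyl chloride, CC(C)(C)[Si](C)(C)Cl
Why: Both acidic groups are silylated and the labile silyl ester is then hydrolysed selectively, which leaves the phenol masked for the esterification and the later oxidation.

Step 13
Reactants: 19 (3aR,4S,5R,7R,8aS)-2,7-dimethyl-4-(propan-2-yl)-3,3a,4,5,6,7,8,8a-octahydroazulene-5,7-diol; 22 3-[(tert-butyldimethylsilyl)oxy]-4-methoxybenzoic acid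
Product: 24 (3aR,4S,5R,7R,8aS)-7-hydroxy-2,7-dimethyl-4-(propan-2-yl)-3,3a,4,5,6,7,8,8a-octahydroazulen-5-yl 3-[(tert-butyldimethylsilyl)oxy]-4-methoxybenzoate, via mixed anhydride 23 (not isolated)
Conditions: 22, 2,4,6-trichlorobenzoyl chloride, Et3N, THF, 23 °C; then 19, DMAP, toluene, 40 °C
Reagents that add atoms: none
Why: Yamaguchi esterification: DMAP is acylated at the less hindered aroyl carbonyl of the mixed anhydride and the secondary C5 hydroxyl takes up the acyl group; the tertiary C7 hydroxyl does not compete and C5 keeps its configuration.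

Step 14
Reactants: 24 (3aR,4S,5R,7R,8aS)-7-hydroxy-2,7-dimethyl-4-(propan-2-yl)-3,3a,4,5,6,7,8,8a-octahydroazulen-5-yl 3-[(tert-butyldimethylsilyl)oxy]-4-methoxybenzoate
Product: 25 (1S,2R,3aR,4S,5R,7R,8aS)-1,2-epoxy-7-hydroxy-2,7-dimethyl-4-(propan-2-yl)decahydroazulen-5-yl 3-[(tert-butyldimethylsilyl)oxy]-4-methoxybenzoate
Conditions: VO(acac)2 (10 mol %), t-BuOOH, CH2Cl2, 23 °C
Reagents that add atoms: tert-butyl hydroperoxide, CC(C)(C)OO
Why: Epoxidation directed by the tertiary bis‑homoallylic C7 hydroxyl: C8 leaves C8a on the α‑face of the cyclopentene, so the vanadium alkoxide on C7 should reach only that face of C1=C2 and deliver oxygen syn to C7–OH, giving (1S,2R); the syn epoxide cannot be opened by the same hydroxyl, which would need backside access.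

Step 15
Reactants: 25 (1S,2R,3aR,4S,5R,7R,8aS)-1,2-epoxy-7-hydroxy-2,7-dimethyl-4-(propan-2-yl)decahydroazulen-5-yl 3-[(tert-butyldimethylsilyl)oxy]-4-methoxybenzoate
Product: 26 (1S,2R,3aR,4S,5R,7R,8aS)-1,2-epoxy-7-hydroxy-2,7-dimethyl-4-(propan-2-yl)decahydroazulen-5-yl 3-hydroxy-4-methoxybenzoate
Conditions: Bu4NF, AcOH, THF, 0 °C
Reagents that add atoms: none
Why: Fluoride cleaves the aryl silyl ether; acetic acid buffers the phenoxide so that neither acyl migration nor base‑ or acid‑induced epoxide opening takes place.

## Compound list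

1 | methyl 3-methylbutanoate | COC(=O)CC(C)C | starting material
2 | lithium 1-methoxy-3-methylbut-1-en-1-olate | COC(O[Li])=CC(C)C | intermediate
3 | [(1-methoxy-3-methylbut-1-en-1-yl)oxy]trimethylsilane (E/Z mixture) | COC(O[Si](C)(C)C)=CC(C)C | intermediate
4 | (4R)-4-[(tert-butyldimethylsilyl)oxy]cyclopent-2-en-1-one | O=C1C=C[C@H](O[Si](C)(C)C(C)(C)C)C1 | starting material
5 | methyl 2-[(1S,5R)-5-[(tert-butyldimethylsilyl)oxy]-3-[(trimethylsilyl)oxy]cyclopent-2-en-1-yl]-3-methylbutanoate | COC(=O)C(C(C)C)[C@@H]1C=C(O[Si](C)(C)C)C[C@H]1O[Si](C)(C)C(C)(C)C | intermediate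
6 | methyl 2-[(1S,2R)-2-[(tert-butyldimethylsilyl)oxy]-4-oxocyclopentyl]-3-methylbutanoate | COC(=O)C(C(C)C)[C@@H]1CC(=O)C[C@H]1O[Si](C)(C)C(C)(C)C | intermediate
7 | methyl 3-methyl-2-[(1R)-4-oxocyclopent-2-en-1-yl]butanoate | COC(=O)C(C(C)C)[C@@H]1CC(=O)C=C1 | intermediate
8 | dichlorocerium alkoxide of methyl 2-[(1R,4S)-4-hydroxy-4-methylcyclopent-2-en-1-yl]-3-methylbutanoate | COC(=O)C(C(C)C)[C@@H]1C[C@](C)(O[Ce](Cl)Cl)C=C1 | intermediate
9 | (1S,5R)-1-methyl-4-(propan-2-yl)-2-oxabicyclo[3.2.1]oct-6-en-3-one (both C4 epimers) | O=C1O[C@]2(C)C=C[C@@H](C2)C1C(C)C | intermediate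
10 | lithium (1S,5R)-1-methyl-4-(propan-2-yl)-2-oxabicyclo[3.2.1]octa-3,6-dien-3-olate | [Li]OC=1O[C@]2(C)C=C[C@@H](C2)C=1C(C)C | intermediate
11 | (1S,4S,5R)-1-methyl-4-(propan-2-yl)-2-oxabicyclo[3.2.1]oct-6-en-3-one | O=C1O[C@]2(C)C=C[C@@H](C2)[C@@H]1C(C)C | intermediate
12 | [2-(chloromethyl)prop-2-en-1-yl]trimethylsilane | ClCC(=C)C[Si](C)(C)C | starting material
13 | {2-[(trimethylsilyl)methyl]prop-2-en-1-yl}magnesium chloride | C[Si](C)(C)CC(=C)C[Mg]Cl | intermediate
14 | (2S)-3-methyl-2-[(1R,2S)-4-methyl-2-{2-[(trimethylsilyl)methyl]prop-2-en-1-yl}cyclopent-3-en-1-yl]butanoic acid | OC(=O)[C@@H](C(C)C)[C@@H]1CC(C)=C[C@H]1CC(=C)C[Si](C)(C)C | intermediate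
15 | (2S)-3-methyl-2-[(1R,2S)-4-methyl-2-{2-[(trimethylsilyl)methyl]prop-2-en-1-yl}cyclopent-3-en-1-yl]butan-1-ol | OC[C@@H](C(C)C)[C@@H]1CC(C)=C[C@H]1CC(=C)C[Si](C)(C)C | intermediate
16 | (2S)-3-methyl-2-[(1R,2S)-4-methyl-2-{2-[(trimethylsilyl)methyl]prop-2-en-1-yl}cyclopent-3-en-1-yl]butanal | O=C[C@@H](C(C)C)[C@@H]1CC(C)=C[C@H]1CC(=C)C[Si](C)(C)C | intermediate
17 | (3aR,4S,5R,8aS)-2-methyl-7-methylidene-4-(propan-2-yl)-3,3a,4,5,6,7,8,8a-octahydroazulen-5-ol | O[C@@H]1CC(=C)C[C@H]2[C@@H](CC(C)=C2)[C@@H]1C(C)C | intermediate
18 | (2R,3a'R,4'S,5'R,8a'S)-2'-methyl-4'-(propan-2-yl)-3',3a',4',5',8',8a'-hexahydro-6'H-spiro[oxirane-2,7'-azulen]-5'-ol | O[C@@H]1C[C@@]2(CO2)C[C@H]2[C@@H](CC(C)=C2)[C@@H]1C(C)C | intermediate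
19 | (3aR,4S,5R,7R,8aS)-2,7-dimethyl-4-(propan-2-yl)-3,3a,4,5,6,7,8,8a-octahydroazulene-5,7-diol | O[C@@H]1C[C@](C)(O)C[C@H]2[C@@H](CC(C)=C2)[C@@H]1C(C)C | intermediate
20 | 3-hydroxy-4-methoxybenzoic acid | COc1ccc(C(=O)O)cc1O | starting material
21 | tert-butyldimethylsilyl 3-[(tert-butyldimethylsilyl)oxy]-4-methoxybenzoate | COc1ccc(C(=O)O[Si](C)(C)C(C)(C)C)cc1O[Si](C)(C)C(C)(C)C | intermediate
22 | 3-[(tert-butyldimethylsilyl)oxy]-4-methoxybenzoic acid | COc1ccc(C(=O)O)cc1O[Si](C)(C)C(C)(C)C | intermediate
23 | 3-[(tert-butyldimethylsilyl)oxy]-4-methoxybenzoic 2,4,6-trichlorobenzoic anhydride | COc1ccc(C(=O)OC(=O)c2c(Cl)cc(Cl)cc2Cl)cc1O[Si](C)(C)C(C)(C)C | intermediate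
24 | (3aR,4S,5R,7R,8aS)-7-hydroxy-2,7-dimethyl-4-(propan-2-yl)-3,3a,4,5,6,7,8,8a-octahydroazulen-5-yl 3-[(tert-butyldimethylsilyl)oxy]-4-methoxybenzoate | COc1ccc(C(=O)O[C@@H]2C[C@](C)(O)C[C@H]3[C@@H](CC(C)=C3)[C@@H]2C(C)C)cc1O[Si](C)(C)C(C)(C)C | intermediate
25 | (1S,2R,3aR,4S,5R,7R,8aS)-1,2-epoxy-7-hydroxy-2,7-dimethyl-4-(propan-2-yl)decahydroazulen-5-yl 3-[(tert-butyldimethylsilyl)oxy]-4-methoxybenzoate | COc1ccc(C(=O)O[C@@H]2C[C@](C)(O)C[C@H]3[C@@H](C[C@@]4(C)O[C@@H]34)[C@@H]2C(C)C)cc1O[Si](C)(C)C(C)(C)C | intermediate
26 | (1S,2R,3aR,4S,5R,7R,8aS)-1,2-epoxy-7-hydroxy-2,7-dimethyl-4-(propan-2-yl)decahydroazulen-5-yl 3-hydroxy-4-methoxybenzoate | COc1ccc(C(=O)O[C@@H]2C[C@](C)(O)C[C@H]3[C@@H](C[C@@]4(C)O[C@@H]34)[C@@H]2C(C)C)cc1O | target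

## Step count and least certain steps

Total step count: 15. Longest linear sequence: 14 steps (steps 1 to 11 and 13 to 15; step 12 prepares the acid component).

**Step 9 (key step).** The most likely failures are protodesilylation of the allylsilane before ring closure, a competing Prins‑type attack of the C1=C2 olefin on the activated aldehyde, and an eroded facial preference at C5 in the seven‑membered transition state. The fallback closes the ring at the acyl oxidation level and sets C5 by reduction. It sets out from 14, which with 1‑chloro‑N,N,2‑trimethylprop‑1‑en‑1‑amine should give (2S)-3-methyl-2-[(1R,2S)-4-methyl-2-{2-[(trimethylsilyl)methyl]prop-2-en-1-yl}cyclopent-3-en-1-yl]butanoyl chloride F1. TiCl4 in CH2Cl2 at −78 °C should then effect intramolecular acylation of the allylsilane to (3aR,4S,8aS)-2-methyl-7-methylidene-4-(propan-2-yl)-3a,4,6,7,8,8a-hexahydroazulen-5(3H)-one F2. Reduction with LiBH(s-Bu)3 in THF at −78 °C, with hydride arriving on the face away from the isopropyl group, returns to the route at 17.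

**Step 6.** The allylic magnesium reagent may add directly to the lactone carbonyl before copper‑mediated substitution, and the tertiary allylic C2–O bond may ionise and re‑close to the fused γ‑lactone. The fallback replaces the organocopper substitution by a palladium‑catalysed Stille‑type allyl–allyl coupling. It sets out from 11 and uses tributyl{2-[(trimethylsilyl)methyl]prop-2-en-1-yl}stannane F3, made from 12 and Bu3SnLi, with Pd2(dba)3 and triphenylarsine in THF. Zerovalent palladium ionises the C2–O bond with inversion and the allyl group is transferred from the metal, so the new bond again forms at C8a anti to the carboxylate; KF work‑up returns to the route at 14.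

**Step 4.** The hindered cerium alkoxide may close the bridged lactone only slowly onto the α‑branched ester, part of the methyl addition may occur on the face of the side chain, and γ‑deprotonation of the enone would erode C3a. The fallback separates addition from ring closure and closes the lactone by carboxyl activation. It sets out from 7; after the organocerium addition and aqueous work‑up, methyl 2-[(1R,4S)-4-hydroxy-4-methylcyclopent-2-en-1-yl]-3-methylbutanoate F4 is isolated. LiOH in aqueous THF should give 2-[(1R,4S)-4-hydroxy-4-methylcyclopent-2-en-1-yl]-3-methylbutanoic acid F5, and 2‑chloro‑1‑methylpyridinium iodide with Et3N should lactonise it, returning to the route at 9.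

**Step 14.** Facial selectivity may be poor if the C7 alkoxide does not reach the α‑face of C1=C2, and the reaction may be slow for a bis‑homoallylic tertiary alcohol. The fallback uses catalyst control before the ester is made. It sets out from 19, which is epoxidised with a fructose‑derived chiral ketone (or its enantiomer, whichever matches the α‑face by the spiro transition‑state model) and KHSO5 under carbonate buffer. This should give (1S,2R,3aR,4S,5R,7R,8aS)-1,2-epoxy-2,7-dimethyl-4-(propan-2-yl)decahydroazulene-5,7-diol F6, which is acylated with 22 under the conditions of step 13 and returns to the route at 25.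

## Further compounds

F1 | step 9 | (2S)-3-methyl-2-[(1R,2S)-4-methyl-2-{2-[(trimethylsilyl)methyl]prop-2-en-1-yl}cyclopent-3-en-1-yl]butanoyl chloride | ClC(=O)[C@@H](C(C)C)[C@@H]1CC(C)=C[C@H]1CC(=C)C[Si](C)(C)C
F2 | step 9 | (3aR,4S,8aS)-2-methyl-7-methylidene-4-(propan-2-yl)-3a,4,6,7,8,8a-hexahydroazulen-5(3H)-one | O=C1CC(=C)C[C@H]2[C@@H](CC(C)=C2)[C@@H]1C(C)C
F3 | step 6 | tributyl{2-[(trimethylsilyl)methyl]prop-2-en-1-yl}stannane | CCCC[Sn](CCCC)(CCCC)CC(=C)C[Si](C)(C)C
F4 | step 4 | methyl 2-[(1R,4S)-4-hydroxy-4-methylcyclopent-2-en-1-yl]-3-methylbutanoate | COC(=O)C(C(C)C)[C@@H]1C[C@](C)(O)C=C1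
F5 | step 4 | 2-[(1R,4S)-4-hydroxy-4-methylcyclopent-2-en-1-yl]-3-methylbutanoic acid | OC(=O)C(C(C)C)[C@@H]1C[C@](C)(O)C=C1
F6 | step 14 | (1S,2R,3aR,4S,5R,7R,8aS)-1,2-epoxy-2,7-dimethyl-4-(propan-2-yl)decahydroazulene-5,7-diol | O[C@@H]1C[C@](C)(O)C[C@H]2[C@@H](C[C@@]3(C)O[C@@H]23)[C@@H]1C(C)C
A1 | alternative 1 | (2S)-3-methyl-2-[(1R,2S)-4-methyl-2-(2-methylprop-2-en-1-yl)cyclopent-3-en-1-yl]butanal | O=C[C@@H](C(C)C)[C@@H]1CC(C)=C[C@H]1CC(C)=C
A2 | alternative 1 | (3R,4S)-5-methyl-4-[(1R,2S)-4-methyl-2-(2-methylprop-2-en-1-yl)cyclopent-3-en-1-yl]hex-1-en-3-ol | C=C[C@@H](O)[C@@H](C(C)C)[C@@H]1CC(C)=C[C@H]1CC(C)=C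
A3 | alternative 1 | (3aR,4S,5S,8aS)-2,7-dimethyl-4-(propan-2-yl)-3,3a,4,5,8,8a-hexahydroazulen-5-ol | O[C@@H]1C=C(C)C[C@H]2[C@@H](CC(C)=C2)[C@@H]1C(C)C
A4 | alternative 2 | methyl (3E)-2-diazo-5-methylhex-3-enoate | COC(=O)C(=[N+]=[N-])/C=C/C(C)C
A5 | alternative 2 | tert-butyldimethyl{[(1E)-3-methylbuta-1,3-dien-1-yl]oxy}silane | CC(=C)/C=C/O[Si](C)(C)C(C)(C)C
A6 | alternative 2 | methyl (3S,4S)-4-[(tert-butyldimethylsilyl)oxy]-6-methyl-3-(propan-2-yl)cyclohepta-1,5-diene-1-carboxylate | COC(=O)C1=C[C@H](C(C)C)[C@H](O[Si](C)(C)C(C)(C)C)C=C(C)C1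
A7 | alternative 3 | tert-butyldimethyl({1-[(1E)-8-methyl-4-methylidenenon-1-en-6-yn-1-yl]cyclopropyl}oxy)silane | CC(C)C#CCC(=C)C/C=C/C1(O[Si](C)(C)C(C)(C)C)CC1
A8 | alternative 3 | (8aS)-2-methylidene-4-(propan-2-yl)-2,3,5,6,8,8a-hexahydroazulen-7(1H)-one | O=C1CCC(C(C)C)=C2CC(=C)C[C@H]2C1
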